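The oxane ring (O1, C2 aryl, C3 cinnamyl, C5 carbinol-bearing) is cut at O1–C6 and C4–C5. The key step joins a palladium π-allyl/alkoxide 1,4-dipole (O1–C2–C3–C4, from a Morita–Baylis–Hillman-derived hydroxy allyl carbonate) to an aryl vinyl ketone (C6=C5–C8=O) by oxa-Michael addition and intramolecular allylation. It exploits the 1,3-relation of O1 and C4 across C3: the exocyclic cinnamyl CH2 on C3 is the second allyl terminus and reappears as a 3-methylidene handle. C2 comes from the precursor. C3 and C5 are then set by hydroboration and kinetic protonation, each receiving hydrogen on the face opposite the C2 aryl group. The carbinol carbon is set by CBS reduction.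

Key step: step 7

Remark: ArT = 4-(triisopropylsilyloxy)phenyl; ring positions use the oxane numbering of the target and C8 is the carbinol carbon; compounds 1, 3, 7 and all reagents are taken as commercial.

Step 1
Reactants: 1 4-hydroxybenzaldehyde
Product: 2 4-(triisopropylsilyloxy)benzaldehyde
Conditions: i-Pr3SiCl, imidazole, DMF, 25 °C
Reagents that add atoms: triisopropylsilyl chloride, CC(C)[Si](Cl)(C(C)C)C(C)C
Why: Imidazole-promoted silylation of the phenol; the triisopropylsilyl aryl ether is chosen because it should survive alkoxides, i-Bu2AlH, lithium amides and aqueous carbonate until fluoride removes it.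

Step 2
Reactants: 2 4-(triisopropylsilyloxy)benzaldehyde; 3 1,1,1,3,3,3-hexafluoropropan-2-yl acrylate
Product: 4 1,1,1,3,3,3-hexafluoropropan-2-yl (S)-2-[hydroxy(ArT)methyl]prop-2-enoate
Conditions: α-isocupreine (10 mol %), DMF, −55 °C
Reagents that add atoms: none
Why: Asymmetric Morita–Baylis–Hillman reaction in which the cinchona-derived amine adds to the activated acrylate and its phenolic OH organizes the aldol step; the quinine-derived α-isocupreine (pseudoenantiomer of β-isocupreidine, which gives the (R) series) should deliver the (S)-carbinol that becomes C2.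

Step 3
Reactants: 4 hexafluoroisopropyl (S)-2-[hydroxy(ArT)methyl]prop-2-enoate
Product: 5 (S)-2-methylidene-1-ArT-propane-1,3-diol
Conditions: i-Bu2AlH (3.5 equiv), CH2Cl2, −78 → −20 °C; aq. potassium sodium tartrate
Reagents that add atoms: none
Why: 1,2-Reduction of the activated acrylate ester to the allylic alcohol by i-Bu2AlH, which leaves the aryl silyl ether and the carbinol stereocentre untouched.

Step 4
Reactants: 5 (S)-2-methylidene-1-ArT-propane-1,3-diol
Product: 6 tert-butyl (S)-2-[hydroxy(ArT)methyl]prop-2-en-1-yl carbonate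
Conditions: Boc2O (1.05 equiv), DMAP (5 mol %), CH2Cl2, −20 → 0 °C
Reagents that add atoms: di-tert-butyl dicarbonate, CC(C)(C)OC(=O)OC(=O)OC(C)(C)C
Why: Chemoselective carbonate formation at the unhindered primary allylic hydroxyl over the hindered secondary benzylic one, which leaves exactly one allylic leaving group in the molecule.

Step 5
Reactants: 2 4-(triisopropylsilyloxy)benzaldehyde; 7 vinylmagnesium bromide
Product: 8 rac-1-ArT-prop-2-en-1-ol
Conditions: CH2=CHMgBr, THF, −78 → 0 °C; aq. NH4Cl
Reagents that add atoms: none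
Why: 1,2-Addition of a vinyl Grignard reagent to the aldehyde; the configuration of the carbinol is irrelevant because it is oxidized in step 6.

Step 6
Reactants: 8 rac-1-ArT-prop-2-en-1-ol
Product: 9 1-ArT-prop-2-en-1-one
Conditions: MnO2 (excess), CH2Cl2, 25 °C
Reagents that add atoms: none
Why: MnO2 oxidation of a benzylic and allylic alcohol to the aryl vinyl ketone under neutral conditions; 9 should be used at once because such enones polymerize on storage.

Step 7
Reactants: 6 tert-butyl (S)-2-[hydroxy(ArT)methyl]prop-2-en-1-yl carbonate; 9 1-ArT-prop-2-en-1-one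
Product: 10 (2R)-5-(ArT-carbonyl)-3-methylidene-2-ArT-oxane (both C5 epimers)
Conditions: Pd2(dba)3 (2.5 mol %), Xantphos (6 mol %), THF, 0 → 25 °C; 9 (1.5 equiv) added over 2 h
Reagents that add atoms: none
Why: Zerovalent palladium ionizes the only allylic leaving group of 6, the primary tert-butyl carbonate, and the tert-butoxide released with CO2 deprotonates the neighbouring secondary alcohol to give an alkoxide/π-allyl 1,4-dipole; the alkoxide adds to the β-carbon of 9 (oxa-Michael, O1–C6) and the resulting enolate attacks a terminus of the π-allyl unit (C4–C5), returning zerovalent palladium. The closest known reaction type is the palladium-catalysed oxa-[4+2] annulation of 2-methylidenetrimethylene carbonates and 2-(hydroxymethyl)allyl carbonates with electron-poor alkenes, an oxa-Michael/Tsuji–Trost cascade. The single ring closes in a 6-exo-trig allylic alkylation, and because both allyl termini are CH2 groups either one gives the same 3-methylideneoxane. C2 is not part of the allyl system and its C–O bond is never broken, so the configuration set in step 2 is carried through as (2R). C5 is formed without useful control (the extended, equatorial-type enolate transition state should favour the 2,5-trans isomer), which is accepted because this centre is erased in step 8 and set in step 11. The step needs chemoselectivity for oxa-Michael/C-allylation over O-allylation, oxetane closure and anionic polymerization of 9, which the single leaving group, the unhindered acceptor, its slow addition and the six-membered ring closure should secure.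

Step 8
Reactants: 10 (2R)-5-(ArT-carbonyl)-3-methylidene-2-ArT-oxane
Product: 12 (2R)-3-methylidene-2-ArT-5-[ArT(trimethylsilyloxy)methylidene]oxane (E/Z mixture), via lithium enolate 11 (not isolated)
Conditions: LiN(i-Pr)2 (1.1 equiv), THF, −78 °C; Me3SiCl, −78 → 0 °C; non-aqueous work-up
Reagents that add atoms: chlorotrimethylsilane, C[Si](C)(C)Cl
Why: Regiodefined enolization (only C5 carries an α-hydrogen) at −78 °C, where β-elimination of the ring oxygen should be slow, followed by O-silylation; this masks the ketone against 9-BBN and erases the C5 mixture.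

Step 9
Reactants: 2 4-(triisopropylsilyloxy)benzaldehyde
Product: 13 (E)-1-(2-iodoethenyl)-4-(triisopropylsilyloxy)benzene
Conditions: CrCl2 (6 equiv), CHI3 (2 equiv), THF, 0 → 25 °C
Reagents that add atoms: iodoform, IC(I)I
Why: Takai olefination, in which the geminal dichromium reagent formed from CHI3 and CrCl2 adds to the aldehyde and eliminates to the (E)-vinyl iodide.

Step 10
Reactants: 12 (2R)-3-methylidene-2-ArT-5-[ArT(trimethylsilyloxy)methylidene]oxane; 13 (E)-1-(2-iodoethenyl)-4-(triisopropylsilyloxy)benzene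
Product: 16 (2R,3S)-5-(ArT-carbonyl)-2-ArT-3-[(E)-3-ArT-prop-2-en-1-yl]oxane (both C5 epimers), via B-alkyl-9-BBN borane 14 (not isolated), via coupled silyl enol ether 15 (not isolated)
Conditions: 9-BBN-H (1.5 equiv), THF, 0 → 25 °C; then 13, PdCl2(dppf) (5 mol %), AsPh3 (5 mol %), Cs2CO3, DMF/H2O, 25 °C; then 10% aq. citric acid, THF, 0 °C
Reagents that add atoms: none
Why: Hydroboration followed by B-alkyl Suzuki–Miyaura coupling; 9-BBN places boron on the CH2 terminus and, as with 2-substituted methylenecyclohexanes and allylic ethers (A(1,3)-strain model with the C2–H eclipsing the alkene and the aryl group perpendicular to it), should add on the face opposite the C2 aryl group, so that hydrogen enters C3 anti to the aryl and the new CH2 is cis to it (3S), while the coupling retains the (E) geometry and the aqueous medium cleaves the trimethylsilyl enol ether.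

Step 11
Reactants: 16 (2R,3S)-5-(ArT-carbonyl)-2-ArT-3-[(E)-3-ArT-prop-2-en-1-yl]oxane (both C5 epimers)
Product: 18 (2R,3S,5R)-5-(ArT-carbonyl)-2-ArT-3-[(E)-3-ArT-prop-2-en-1-yl]oxane (all-cis), via lithium enolate 17 (not isolated)
Conditions: LiN(i-Pr)2 (1.2 equiv), THF, −78 °C; then 2,6-di-tert-butyl-4-methylphenol (3 equiv), −78 °C; cold pH 7 buffer
Reagents that add atoms: none
Why: Kinetic protonation of an exocyclic enolate; in the chair with the C2 aryl equatorial and the C3 cinnamyl group axial, the axial approach to C5 is blocked by the syn-axial cinnamyl group, so the hindered phenol should deliver the proton from the equatorial side and leave the aroyl group cis to both neighbours (5R), the less stable epimer that equilibration would not give.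

Step 12
Reactants: 18 (2R,3S,5R)-5-(ArT-carbonyl)-2-ArT-3-[(E)-3-ArT-prop-2-en-1-yl]oxane
Product: 19 (R)-ArT[(2R,3S,5R)-2-ArT-3-[(E)-3-ArT-prop-2-en-1-yl]oxan-5-yl]methanol
Conditions: 2-methyl-CBS-oxazaborolidine (0.5 equiv, used as whichever enantiomer gives the (R)-carbinol), catecholborane (2 equiv), toluene, −78 → −40 °C; MeOH, then aq. NaHCO3
Reagents that add atoms: none
Why: Corey–Bakshi–Shibata reduction, in which the oxazaborolidine binds the ketone with the aryl group as the large substituent and should deliver hydride under reagent control to give the (R)-carbinol, under non-basic conditions that do not epimerize C5 and with a borane that spares the styrene.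

Step 13
Reactants: 19 (R)-ArT[(2R,3S,5R)-2-ArT-3-[(E)-3-ArT-prop-2-en-1-yl]oxan-5-yl]methanol
Product: 20 4-[(E)-3-[(2R,3S,5R)-5-[(R)-hydroxy(4-hydroxyphenyl)methyl]-2-(4-hydroxyphenyl)oxan-3-yl]prop-1-en-1-yl]phenol (CNP0182155.1)
Conditions: n-Bu4NF (3.5 equiv), AcOH (3.5 equiv), THF, 0 → 25 °C
Reagents that add atoms: none
Why: Fluoride cleavage of the three aryl silyl ethers; buffering with acetic acid keeps the medium near neutral so that the p-hydroxybenzylic ether at C2 and the benzylic alcohol should neither ionize nor epimerize.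

Compound list
1 | 4-hydroxybenzaldehyde | O=Cc1ccc(O)cc1 | starting material
2 | 4-(triisopropylsilyloxy)benzaldehyde | O=Cc1ccc(O[Si](C(C)C)(C(C)C)C(C)C)cc1 | intermediate
3 | 1,1,1,3,3,3-hexafluoropropan-2-yl acrylate | C=CC(=O)OC(C(F)(F)F)C(F)(F)F | starting material
4 | 1,1,1,3,3,3-hexafluoropropan-2-yl (S)-2-[hydroxy(ArT)methyl]prop-2-enoate | O[C@H](C(=C)C(=O)OC(C(F)(F)F)C(F)(F)F)c1ccc(O[Si](C(C)C)(C(C)C)C(C)C)cc1 | intermediate
5 | (S)-2-methylidene-1-ArT-propane-1,3-diol | O[C@H](C(=C)CO)c1ccc(O[Si](C(C)C)(C(C)C)C(C)C)cc1 | intermediate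
6 | tert-butyl (S)-2-[hydroxy(ArT)methyl]prop-2-en-1-yl carbonate | O[C@H](C(=C)COC(=O)OC(C)(C)C)c1ccc(O[Si](C(C)C)(C(C)C)C(C)C)cc1 | intermediate
7 | vinylmagnesium bromide | C=C[Mg]Br | starting material
8 | rac-1-ArT-prop-2-en-1-ol | C=CC(O)c1ccc(O[Si](C(C)C)(C(C)C)C(C)C)cc1 | intermediate
9 | 1-ArT-prop-2-en-1-one | C=CC(=O)c1ccc(O[Si](C(C)C)(C(C)C)C(C)C)cc1 | intermediate
10 | (2R)-5-(ArT-carbonyl)-3-methylidene-2-ArT-oxane, both C5 epimers | C=C1CC(C(=O)c2ccc(O[Si](C(C)C)(C(C)C)C(C)C)cc2)CO[C@H]1c1ccc(O[Si](C(C)C)(C(C)C)C(C)C)cc1 | intermediate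
11 | lithium enolate of 10 | C=C1CC(=C(O[Li])c2ccc(O[Si](C(C)C)(C(C)C)C(C)C)cc2)CO[C@H]1c1ccc(O[Si](C(C)C)(C(C)C)C(C)C)cc1 | intermediate
12 | (2R)-3-methylidene-2-ArT-5-[ArT(trimethylsilyloxy)methylidene]oxane, E/Z mixture | C=C1CC(=C(O[Si](C)(C)C)c2ccc(O[Si](C(C)C)(C(C)C)C(C)C)cc2)CO[C@H]1c1ccc(O[Si](C(C)C)(C(C)C)C(C)C)cc1 | intermediate
13 | (E)-1-(2-iodoethenyl)-4-(triisopropylsilyloxy)benzene | I/C=C/c1ccc(O[Si](C(C)C)(C(C)C)C(C)C)cc1 | intermediate
14 | 9-{[(2R,3S)-2-ArT-5-[ArT(trimethylsilyloxy)methylidene]oxan-3-yl]methyl}-9-borabicyclo[3.3.1]nonane | B1(C[C@H]2CC(=C(O[Si](C)(C)C)c3ccc(O[Si](C(C)C)(C(C)C)C(C)C)cc3)CO[C@H]2c2ccc(O[Si](C(C)C)(C(C)C)C(C)C)cc2)C2CCCC1CCC2 | intermediate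
15 | (2R,3S)-2-ArT-3-[(E)-3-ArT-prop-2-en-1-yl]-5-[ArT(trimethylsilyloxy)methylidene]oxane | CC(C)[Si](Oc1ccc(/C=C/C[C@H]2CC(=C(O[Si](C)(C)C)c3ccc(O[Si](C(C)C)(C(C)C)C(C)C)cc3)CO[C@H]2c2ccc(O[Si](C(C)C)(C(C)C)C(C)C)cc2)cc1)(C(C)C)C(C)C | intermediate
16 | (2R,3S)-5-(ArT-carbonyl)-2-ArT-3-[(E)-3-ArT-prop-2-en-1-yl]oxane, both C5 epimers | CC(C)[Si](Oc1ccc(/C=C/C[C@H]2CC(C(=O)c3ccc(O[Si](C(C)C)(C(C)C)C(C)C)cc3)CO[C@H]2c2ccc(O[Si](C(C)C)(C(C)C)C(C)C)cc2)cc1)(C(C)C)C(C)C | intermediate
17 | lithium enolate of 16 | CC(C)[Si](Oc1ccc(/C=C/C[C@H]2CC(=C(O[Li])c3ccc(O[Si](C(C)C)(C(C)C)C(C)C)cc3)CO[C@H]2c2ccc(O[Si](C(C)C)(C(C)C)C(C)C)cc2)cc1)(C(C)C)C(C)C | intermediate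
18 | (2R,3S,5R)-5-(ArT-carbonyl)-2-ArT-3-[(E)-3-ArT-prop-2-en-1-yl]oxane | CC(C)[Si](Oc1ccc(/C=C/C[C@H]2C[C@@H](C(=O)c3ccc(O[Si](C(C)C)(C(C)C)C(C)C)cc3)CO[C@H]2c2ccc(O[Si](C(C)C)(C(C)C)C(C)C)cc2)cc1)(C(C)C)C(C)C | intermediate
19 | (R)-ArT[(2R,3S,5R)-2-ArT-3-[(E)-3-ArT-prop-2-en-1-yl]oxan-5-yl]methanol | CC(C)[Si](Oc1ccc(/C=C/C[C@H]2C[C@@H]([C@@H](O)c3ccc(O[Si](C(C)C)(C(C)C)C(C)C)cc3)CO[C@H]2c2ccc(O[Si](C(C)C)(C(C)C)C(C)C)cc2)cc1)(C(C)C)C(C)C | intermediate
20 | 4-[(E)-3-[(2R,3S,5R)-5-[(R)-hydroxy(4-hydroxyphenyl)methyl]-2-(4-hydroxyphenyl)oxan-3-yl]prop-1-en-1-yl]phenol | Oc1ccc(/C=C/C[C@H]2C[C@@H]([C@@H](O)c3ccc(O)cc3)CO[C@H]2c2ccc(O)cc2)cc1 | target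

Total step count: 13. Longest linear sequence: 10 steps (1, 2, 3, 4, 7, 8, 10, 11, 12, 13).

Steps most likely to fail

Step 7. Anionic polymerization of the vinyl ketone and intermolecular O-allylation of the alkoxide may outrun the oxa-Michael/C-allylation cascade, or the enolate may be protonated by tert-butanol and stall at the open-chain adduct. Fallback, from 5 back to 10: the primary allylic hydroxyl of 5 is converted selectively into the chloride (MeSO2Cl, LiCl, 2,4,6-collidine, DMF, 0 °C) to give (S)-2-(chloromethyl)-1-ArT-prop-2-en-1-ol F1. Treatment of F1 with KOt-Bu in THF at −40 °C in the presence of 9 should give a palladium-free Michael-initiated ring closure: the alkoxide adds to the vinyl ketone and the enolate displaces the allylic chloride (direct or allylic displacement give the same ring), so O1–C6 and C4–C5 are still formed in one operation and the route is rejoined at 10.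

Step 11. Facial discrimination in the proton transfer may be insufficient, or the enolate may lose the ring oxygen by β-elimination on warming and re-close under thermodynamic control to the 3,5-trans epimer. Fallback, from 16 back to 18: 16 is enolized and silylated as in step 8 to give 15, and N-bromosuccinimide in THF at −78 °C converts 15 into (2R,3S)-5-bromo-5-(ArT-carbonyl)-2-ArT-3-[(E)-3-ArT-prop-2-en-1-yl]oxane F2. Reduction of F2 with Bu3SnH and catalytic PhSeSePh (benzeneselenol as a fast hydrogen-atom donor that should outrun cyclization onto the styrene), started by Et3B/air at −78 °C, transfers hydrogen to the planar α-keto radical on the face opposite the axial cinnamyl group and should give 18 without any enolate.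

Step 2. Conversion may be low because the electron-rich aldehyde is a poor electrophile in the aldol step of the Morita–Baylis–Hillman cycle, and the ee may be eroded by the competing dioxanone pathway.

Further compounds
F1 | step 7 | (S)-2-(chloromethyl)-1-ArT-prop-2-en-1-ol | O[C@H](C(=C)CCl)c1ccc(O[Si](C(C)C)(C(C)C)C(C)C)cc1
F2 | step 11 | (2R,3S)-5-bromo-5-(ArT-carbonyl)-2-ArT-3-[(E)-3-ArT-prop-2-en-1-yl]oxane, both C5 epimers | CC(C)[Si](Oc1ccc(/C=C/C[C@H]2CC(Br)(C(=O)c3ccc(O[Si](C(C)C)(C(C)C)C(C)C)cc3)CO[C@H]2c2ccc(O[Si](C(C)C)(C(C)C)C(C)C)cc2)cc1)(C(C)C)C(C)C
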